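**Strategy.** The upper flavan is disconnected at O1–C8a of ring A and at C2–C3 of ring C; the interflavan C4–C6 bond is made afterwards from a C4 cation. The key step is a domino aldol/SNAr: the potassium enolate of an α-benzyloxy 2-fluoroaryl ketone adds to 3,4-bis(benzyloxy)benzaldehyde (C2–C3), and the aldolate oxygen displaces the ortho fluoride (O1–C8a), closing ring C as a trans-chromanone. It exploits C4, carried as a ketone: this acidifies C3–H, activates C8a of ring A, and later becomes the cation that arylates C6 of ring D of an 8-bromo-blocked (+)-gallocatechin. A transfer-hydrogenation resolution sets the absolute configuration.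

Key step: step 2

Remark: "4alpha" is read as the C4 aryl group trans to the C3 hydroxyl, which is what the SMILES encodes (upper unit 2R,3S,4S; lower unit 2R,3S). Compounds 8 and 9 are racemic and are drawn as the enantiomer that step 3 carries on.

**Step 1**
Reactants: 1 4-(benzyloxy)-1-bromo-2-fluorobenzene; 2 2-(benzyloxy)-N-methoxy-N-methylacetamide
Product: 5 2-(benzyloxy)-1-[4-(benzyloxy)-2-fluorophenyl]ethan-1-one, via arylmagnesium chloride 3 (not isolated), via magnesium hemiaminal chelate 4 (not isolated)
Conditions: i-PrMgCl·LiCl, THF, 0 °C; then 2, 0 to 23 °C; aq. NH4Cl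
Reagents that add atoms: none
Why: Bromine–magnesium exchange (the ortho-fluoroaryl Grignard reagent should be stable at 0 °C) followed by a Weinreb ketone synthesis, in which the chelated tetrahedral adduct 4 prevents over-addition and releases the ketone only on work-up.

**Step 2**
Reactants: 5 2-(benzyloxy)-1-[4-(benzyloxy)-2-fluorophenyl]ethan-1-one; 6 3,4-bis(benzyloxy)benzaldehyde
Product: 9 rac-(2R*,3R*)-trans-3,7-bis(benzyloxy)-2-[3,4-bis(benzyloxy)phenyl]chroman-4-one, via potassium enolate 7 (not isolated), via potassium aldolate 8 (not isolated)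
Conditions: KN(SiMe3)2, THF, −78 °C; then 6, −78 to 40 °C; then DBU (cat.), 23 °C
Reagents that add atoms: none
Why: KN(SiMe3)2 converts 5 into the chelated potassium (Z)-enolate 7, which adds through C3 to the aldehyde carbon of 6 (the future C2) in a reversible aldol addition, and the aldolate oxygen of 8 then attacks C8a of ring A, ortho to the ketone, in an addition–elimination displacement of fluoride; the closest known reaction type is the domino aldol/SNAr annulation of ortho-fluoroaryl ketones. Ring C is closed in a six-membered exo mode by O1 on C8a, the charge of the Meisenheimer complex resting on the C4 carbonyl. The new stereocentres C2 and C3 are under thermodynamic control: the aldol step is reversible, C3–H stays acidic beside the ketone, and DBU should converge the material on the diequatorial 2,3-trans chromanone, formed as a racemate that step 3 resolves. The step needs ring closure to outrun dehydration to the α-benzyloxychalcone and intermolecular attack on the aryl fluoride; the aprotic medium (hydroxide is a poor leaving group), the non-nucleophilic base and the intramolecular six-membered geometry should secure this. The 7-benzyloxy group is meta to the fluorine, so it places no charge on the carbon under attack.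

**Step 3**
Reactants: 9 rac-trans-3,7-bis(benzyloxy)-2-[3,4-bis(benzyloxy)phenyl]chroman-4-one
Product: 10 (2R,3S,4R)-3,7-bis(benzyloxy)-2-[3,4-bis(benzyloxy)phenyl]chroman-4-ol
Conditions: RuCl[(S,S)-TsDPEN](p-cymene) (cat.), HCO2H/Et3N (5:2), EtOAc, 23 °C, stopped near half conversion; chromatography
Reagents that add atoms: none
Why: Noyori–Ikariya asymmetric transfer hydrogenation run as a kinetic resolution: the (S,S) catalyst delivers hydride to the C4 face that is the unhindered axial face only in the (2R,3R) enantiomer, so this enantiomer should be reduced to the all-equatorial 3,4-trans alcohol while the (2S,3S) ketone is left and separated (the C4 configuration is not needed later).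

**Step 4**
Reactants: 11 (+)-gallocatechin
Product: 12 5,7,3',4',5'-penta-O-benzyl-(+)-gallocatechin
Conditions: BnBr, K2CO3, DMF, 0 to 23 °C, argon
Reagents that add atoms: benzyl bromide, BrCc1ccccc1
Why: Williamson etherification in which carbonate deprotonates only the five phenols, so the secondary 3-hydroxyl stays free and the two stereocentres are not touched.

**Step 5**
Reactants: 12 5,7,3',4',5'-penta-O-benzyl-(+)-gallocatechin
Product: 13 8-bromo-5,7,3',4',5'-penta-O-benzyl-(+)-gallocatechin
Conditions: NBS, CH2Cl2, −78 to 0 °C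
Reagents that add atoms: N-bromosuccinimide, O=C1CCC(=O)N1Br
Why: Electrophilic aromatic bromination of the most electron-rich ring (phloroglucinol-type ring D) at C8, the less hindered of its two free positions between O1 and the 7-benzyloxy group, which leaves C6 as the only nucleophilic carbon.

**Step 6**
Reactants: 10 (2R,3S,4R)-3,7-bis(benzyloxy)-2-[3,4-bis(benzyloxy)phenyl]chroman-4-ol; 13 8-bromo-5,7,3',4',5'-penta-O-benzyl-(+)-gallocatechin (excess)
Product: 15 protected (4α,6) dimer (upper unit 3,7,3',4'-tetra-O-benzyl, lower unit 8-bromo-5,7,3',4',5'-penta-O-benzyl), via C4 benzylic cation 14 (not isolated)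
Conditions: Me3SiOTf (cat.), 4 Å molecular sieves, CH2Cl2, −78 to −30 °C; aq. NaHCO3
Reagents that add atoms: none
Why: Friedel–Crafts alkylation of the proanthocyanidin type: ionisation of the 4-hydroxyl gives a cation stabilised by the para 7-benzyloxy group and by O1, which should be attacked by C6 of ring D (C8 is blocked by bromine) on the face anti to the 3-benzyloxy group, setting C4 as 4α (3,4-trans, 4S).

**Step 7**
Reactants: 15 protected (4α,6) dimer (upper unit 3,7,3',4'-tetra-O-benzyl, lower unit 8-bromo-5,7,3',4',5'-penta-O-benzyl)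
Product: 16 target
Conditions: H2 (1 atm), Pd(OH)2/C, NaOAc, THF/MeOH, 23 °C
Reagents that add atoms: none
Why: Catalytic hydrogenolysis should cleave the nine benzyl ethers and the C8–Br bond in one operation, with NaOAc buffering the HBr so that the interflavan bond and the five stereocentres are left untouched.

**Compound list**

1 | 4-(benzyloxy)-1-bromo-2-fluorobenzene | Fc1cc(OCc2ccccc2)ccc1Br | starting material
2 | 2-(benzyloxy)-N-methoxy-N-methylacetamide | CON(C)C(=O)COCc1ccccc1 | starting material
3 | [4-(benzyloxy)-2-fluorophenyl]magnesium chloride (LiCl complex) | Fc1cc(OCc2ccccc2)ccc1[Mg]Cl | intermediate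
4 | chloromagnesium hemiaminal chelate, the tetrahedral adduct of 3 and 2 | CON(C)C(O[Mg]Cl)(COCc1ccccc1)c1ccc(OCc2ccccc2)cc1F | intermediate
5 | 2-(benzyloxy)-1-[4-(benzyloxy)-2-fluorophenyl]ethan-1-one | O=C(COCc1ccccc1)c1ccc(OCc2ccccc2)cc1F | intermediate
6 | 3,4-bis(benzyloxy)benzaldehyde | O=Cc1ccc(OCc2ccccc2)c(OCc2ccccc2)c1 | starting material
7 | potassium (Z)-enolate of 5 | [K+].[O-]/C(=C\OCc1ccccc1)c1ccc(OCc2ccccc2)cc1F | intermediate
8 | potassium anti-(1R*,2R*)-2-(benzyloxy)-3-[4-(benzyloxy)-2-fluorophenyl]-1-[3,4-bis(benzyloxy)phenyl]-3-oxopropan-1-olate (racemic, one enantiomer drawn) | [K+].[O-][C@H](c1ccc(OCc2ccccc2)c(OCc2ccccc2)c1)[C@@H](OCc1ccccc1)C(=O)c1ccc(OCc2ccccc2)cc1F | intermediate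
9 | rac-(2R*,3R*)-trans-3,7-bis(benzyloxy)-2-[3,4-bis(benzyloxy)phenyl]chroman-4-one (racemic, the (2R,3R) enantiomer drawn) | c1ccc(COc2ccc3c(c2)O[C@H](c2ccc(OCc4ccccc4)c(OCc4ccccc4)c2)[C@@H](OCc2ccccc2)C3=O)cc1 | intermediate
10 | (2R,3S,4R)-3,7-bis(benzyloxy)-2-[3,4-bis(benzyloxy)phenyl]chroman-4-ol (2,3-trans-3,4-trans) | c1ccc(COc2ccc3c(c2)O[C@H](c2ccc(OCc4ccccc4)c(OCc4ccccc4)c2)[C@@H](OCc2ccccc2)[C@@H]3O)cc1 | intermediate
11 | (+)-gallocatechin, (2R,3S) | Oc1cc(O)c2c(c1)O[C@H](c1cc(O)c(O)c(O)c1)[C@@H](O)C2 | starting material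
12 | 5,7,3',4',5'-penta-O-benzyl-(+)-gallocatechin, (2R,3S), 3-OH free | c1ccc(COc2cc(OCc3ccccc3)c3c(c2)O[C@H](c2cc(OCc4ccccc4)c(OCc4ccccc4)c(OCc4ccccc4)c2)[C@@H](O)C3)cc1 | intermediate
13 | 8-bromo-5,7,3',4',5'-penta-O-benzyl-(+)-gallocatechin, (2R,3S) | c1ccc(COc2cc(OCc3ccccc3)c3c(c2Br)O[C@H](c2cc(OCc4ccccc4)c(OCc4ccccc4)c(OCc4ccccc4)c2)[C@@H](O)C3)cc1 | intermediate
14 | (2R,3S)-3,7-bis(benzyloxy)-2-[3,4-bis(benzyloxy)phenyl]chroman-4-ylium cation | c1ccc(COc2ccc3c(c2)O[C@H](c2ccc(OCc4ccccc4)c(OCc4ccccc4)c2)[C@@H](OCc2ccccc2)[CH+]3)cc1 | intermediate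
15 | protected (4α,6) dimer (upper unit 3,7,3',4'-tetra-O-benzyl, lower unit 8-bromo-5,7,3',4',5'-penta-O-benzyl); upper unit 2R,3S,4S, lower unit 2R,3S, lower 3-OH free | c1ccc(COc2ccc3c(c2)O[C@H](c2ccc(OCc4ccccc4)c(OCc4ccccc4)c2)[C@@H](OCc2ccccc2)[C@@H]3c2c(OCc3ccccc3)c(Br)c3c(c2OCc2ccccc2)C[C@H](O)[C@@H](c2cc(OCc4ccccc4)c(OCc4ccccc4)c(OCc4ccccc4)c2)O3)cc1 | intermediate
16 | target | Oc1ccc2c(c1)O[C@H](c1ccc(O)c(O)c1)[C@@H](O)[C@@H]2c1c(O)cc2c(c1O)C[C@H](O)[C@@H](c1cc(O)c(O)c(O)c1)O2 | target

**Step count and risks**

Total step count: 7. Longest linear sequence: 5 steps (steps 1, 2, 3, 6, 7); steps 4 and 5 prepare the lower unit.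

Steps most likely to fail:

1. Step 2. The aldolate may revert by retro-aldol cleavage or lose water to the chalcone faster than its oxygen displaces fluoride, because the electron-rich aldehyde makes the aldol equilibrium unfavourable under strongly basic conditions. Fallback: setting out from 5, silylation with Me3SiOTf and Et3N in CH2Cl2 should give the (Z)-trimethylsilyl enol ether F1. F1 and aldehyde 6 would then be combined in DMF with catalytic anhydrous CsF (23 to 60 °C), so that a fluoride-triggered Mukaiyama-type aldol addition delivers the naked alkoxide without any strong base. The alkoxide closes ring C by the same fluoride displacement, and the released fluoride carries the chain. The route is rejoined at 9.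

2. Step 6. Ionisation of the 4-hydroxyl is reversible and the bromine-deactivated, hindered ring D may capture the cation slowly, so that self-alkylation of ring A of the electrophile or erosion of facial selectivity at C4 competes.

3. Step 3. The catalyst may discriminate poorly between the two enantiomers of the trans-3-benzyloxy ketone, giving alcohol of insufficient enantiomeric purity at useful conversion. Fallback: setting out from 9, reduction of the whole racemate with NaBH4 in THF/MeOH should give 10 together with its (2S,3R,4S) enantiomer F2. The mixture would be coupled with enantiopure 13 as in step 6, giving 15 and the diastereomeric ent-fisetinidol-(4β,6) adduct F3. These two are diastereomers and would be separated by chromatography, the route being rejoined at 15.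

**Further compounds**

F1 | step 2 | (Z)-trimethylsilyl enol ether of 5, (Z)-{[2-(benzyloxy)-1-[4-(benzyloxy)-2-fluorophenyl]ethenyl]oxy}trimethylsilane | C[Si](C)(C)O/C(=C\OCc1ccccc1)c1ccc(OCc2ccccc2)cc1F
F2 | step 3 | (2S,3R,4S)-3,7-bis(benzyloxy)-2-[3,4-bis(benzyloxy)phenyl]chroman-4-ol, the enantiomer of 10 | c1ccc(COc2ccc3c(c2)O[C@@H](c2ccc(OCc4ccccc4)c(OCc4ccccc4)c2)[C@H](OCc2ccccc2)[C@H]3O)cc1
F3 | step 3 | protected (4β,6) dimer (upper unit 3,7,3',4'-tetra-O-benzyl, lower unit 8-bromo-5,7,3',4',5'-penta-O-benzyl); upper unit 2S,3R,4R, lower unit 2R,3S | c1ccc(COc2ccc3c(c2)O[C@@H](c2ccc(OCc4ccccc4)c(OCc4ccccc4)c2)[C@H](OCc2ccccc2)[C@H]3c2c(OCc3ccccc3)c(Br)c3c(c2OCc2ccccc2)C[C@H](O)[C@@H](c2cc(OCc4ccccc4)c(OCc4ccccc4)c(OCc4ccccc4)c2)O3)cc1
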